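The route rests on cutting two bonds of the hexahydronaphthalene at once: C1–C2 of ring A and the chain CH2–CH= bond at the exocyclic alkene. A single palladium cascade forms both. The π-allyl from a cyclohexenylmethyl acetate carrying a butynyl arm adds syn across its terminal alkyne, closing ring A, and the alkenylpalladium is captured by a B-alkyl-9-BBN made from a vinyl-1,2-dioxane ester that already holds all three stereocentres. What the step exploits: at the exocyclic C2=CH double bond of ring A, the dioxane-bearing chain and the ring CH2 at C1 lie on the same side, as syn addition to an alkyne followed by retentive coupling requires. Ester hydrolysis then gives the acid.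

Key step: step 19

Remark: locants C1, C2, C4a and C8a are those of the hexahydronaphthalene of the target; it is assumed that a saturated 1,2-dioxane tolerates 9-BBN and zerovalent palladium at or below 50 °C, as dialkyl peroxides generally do.

Step 1
Reactants: 1 2,2-dimethylcyclohexanone
Product: 2 methyl 3,3-dimethyl-2-oxocyclohexane-1-carboxylate
Conditions: NaH (2.2 equiv), (MeO)2CO (3 equiv), THF, reflux; then aq. HCl
Reagents that add atoms: dimethyl carbonate, COC(=O)OC
Why: Claisen-type C-acylation of the ketone enolate, which can form only on the CH2 side, driven by deprotonation of the β-keto ester; the new centre is enolisable and disappears in step 2.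

Step 2
Reactants: 2 methyl 3,3-dimethyl-2-oxocyclohexane-1-carboxylate
Product: 3 methyl 3,3-dimethyl-2-{[(trifluoromethyl)sulfonyl]oxy}cyclohex-1-ene-1-carboxylate
Conditions: NaH, Et2O, 0 °C; then Tf2O, 0 °C → rt
Reagents that add atoms: trifluoromethanesulfonic anhydride, O=S(=O)(OS(=O)(=O)C(F)(F)F)C(F)(F)F
Why: O-sulfonylation of the sodium enolate (enol triflate formation); enolisation is possible only toward the ester-bearing carbon, so one alkene isomer should result.

Step 3
Reactants: 4 4-(trimethylsilyl)but-3-yn-1-ol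
Product: 5 (4-iodobut-1-yn-1-yl)trimethylsilane
Conditions: I2, PPh3, imidazole, CH2Cl2, 0 °C → rt
Reagents that add atoms: iodine, [I][I]
Why: Appel-type iodination of a primary alcohol through the alkoxyphosphonium salt.

Step 4
Reactants: 3 methyl 3,3-dimethyl-2-{[(trifluoromethyl)sulfonyl]oxy}cyclohex-1-ene-1-carboxylate; 5 (4-iodobut-1-yn-1-yl)trimethylsilane
Product: 7 methyl 3,3-dimethyl-2-[4-(trimethylsilyl)but-3-yn-1-yl]cyclohex-1-ene-1-carboxylate, via alkylzinc iodide 6 (not isolated)
Conditions: 5, Zn dust (activated: BrCH2CH2Br, Me3SiCl), LiCl, THF, 40 °C → 6; then 3, PdCl2(dppf) (5 mol%), THF/NMP, 60 °C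
Reagents that add atoms: none
Why: Negishi coupling: the electron-poor β-(triflyloxy) enoate adds readily to zerovalent palladium, the primary alkylzinc iodide tolerates ester and silylalkyne, and the wide-bite-angle dppf ligand favours reductive elimination over β-hydride loss at the carbon flanked by the gem-dimethyl group.

Step 5
Reactants: 7 methyl 3,3-dimethyl-2-[4-(trimethylsilyl)but-3-yn-1-yl]cyclohex-1-ene-1-carboxylate
Product: 8 {3,3-dimethyl-2-[4-(trimethylsilyl)but-3-yn-1-yl]cyclohex-1-en-1-yl}methanol
Conditions: DIBAL-H (2.5 equiv), CH2Cl2, −78 → 0 °C; aq. Rochelle salt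
Reagents that add atoms: none
Why: Hydride reduction of the conjugated ester in the 1,2-sense to the allylic alcohol; the tetrasubstituted alkene and the silylalkyne are inert to DIBAL-H at low temperature.

Step 6
Reactants: 8 {3,3-dimethyl-2-[4-(trimethylsilyl)but-3-yn-1-yl]cyclohex-1-en-1-yl}methanol
Product: 9 [2-(but-3-yn-1-yl)-3,3-dimethylcyclohex-1-en-1-yl]methanol
Conditions: K2CO3 (cat.), MeOH, rt
Reagents that add atoms: none
Why: Base-catalysed protodesilylation of the alkynylsilane by methanol frees the terminal alkyne needed for the cascade.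

Step 7
Reactants: 9 [2-(but-3-yn-1-yl)-3,3-dimethylcyclohex-1-en-1-yl]methanol
Product: 10 [2-(but-3-yn-1-yl)-3,3-dimethylcyclohex-1-en-1-yl]methyl acetate
Conditions: Ac2O, pyridine, DMAP (cat.), CH2Cl2, 0 °C → rt
Reagents that add atoms: acetic anhydride, CC(=O)OC(C)=O
Why: DMAP-catalysed acetylation of the primary allylic alcohol gives the leaving group for π-allyl formation.

Step 8
Reactants: 11 geranyl acetate [(2E)-3,7-dimethylocta-2,6-dien-1-yl acetate]
Product: 12 (2E)-3-methyl-6-oxohex-2-en-1-yl acetate
Conditions: O3 (1 equiv, Sudan Red 7B end point), CH2Cl2/MeOH, −78 °C; then Me2S, −78 °C → rt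
Reagents that add atoms: ozone, [O-][O+]=O
Why: Chemoselective ozonolysis: electrophilic ozone cleaves the electron-rich isopropylidene alkene well before the alkene deactivated by the allylic acetate, and the dye end point guards against over-ozonation.

Step 9
Reactants: 12 (2E)-3-methyl-6-oxohex-2-en-1-yl acetate
Product: 13 (2E,6S,7R)-6-hydroxy-3,7-dimethylnona-2,8-dien-1-yl acetate
Conditions: (E)-crotyl-B(Ipc)2 (Ipc from (−)-α-pinene, 1.3 equiv, pre-formed solution), THF/Et2O, −78 °C; then pH 7 buffer, MeOH, 30% H2O2, 0 °C → rt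
Reagents that add atoms: (E)-crotyldiisopinocampheylborane (isopinocampheyl groups from (−)-α-pinene), C/C=C/CB([C@H]1C[C@H]2C[C@@H]([C@@H]1C)C2(C)C)[C@H]1C[C@H]2C[C@@H]([C@@H]1C)C2(C)C
Why: Brown crotylboration through a closed chair (Zimmerman–Traxler) transition state: the E-crotyl unit gives the 6,7-anti relationship and the isopinocampheyl groups direct attack to the Re face of the aldehyde, setting 6S and 7R together, while the neutral peroxide work-up keeps the acetate.

Step 10
Reactants: 13 (2E,6S,7R)-6-hydroxy-3,7-dimethylnona-2,8-dien-1-yl acetate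
Product: 14 (2E,6S,7R)-6-[(methanesulfonyl)oxy]-3,7-dimethylnona-2,8-dien-1-yl acetate
Conditions: MsCl, Et3N, CH2Cl2, −10 → 0 °C
Reagents that add atoms: methanesulfonyl chloride, CS(=O)(=O)Cl
Why: Sulfonylation of the secondary alcohol with retention turns the carbinol into the leaving group for the later ring closure.

Step 11
Reactants: 14 (2E,6S,7R)-6-[(methanesulfonyl)oxy]-3,7-dimethylnona-2,8-dien-1-yl acetate
Product: 15 (3R,4S,7E)-9-hydroxy-3,7-dimethylnona-1,7-dien-4-yl methanesulfonate
Conditions: K2CO3 (0.2 equiv), MeOH, 0 °C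
Reagents that add atoms: none
Why: Carbonate-catalysed methanolysis removes the acetate; the secondary mesylate has no nucleophile within reach and should survive cold, weakly basic methanol.

Step 12
Reactants: 15 (3R,4S,7E)-9-hydroxy-3,7-dimethylnona-1,7-dien-4-yl methanesulfonate
Product: 16 (3R,4S)-6-[(2S,3S)-3-(hydroxymethyl)-2-methyloxiran-2-yl]-3-methylhex-1-en-4-yl methanesulfonate
Conditions: Ti(OiPr)4 (10 mol%), L-(+)-diethyl tartrate (12 mol%), t-BuOOH (2 equiv), 4 Å MS, CH2Cl2, −20 °C
Reagents that add atoms: tert-butyl hydroperoxide, CC(C)(C)OO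
Why: Sharpless asymmetric epoxidation: only the allylic alcohol alkene binds to titanium, and with L-(+)-tartrate oxygen is delivered to the face that gives the (2S,3S)-oxirane, as for geraniol itself; vinyl group and mesylate are spectators.

Step 13
Reactants: 16 (3R,4S)-6-[(2S,3S)-3-(hydroxymethyl)-2-methyloxiran-2-yl]-3-methylhex-1-en-4-yl methanesulfonate
Product: 17 (3R,4S,7R,8S)-7-hydroperoxy-8,9-dihydroxy-3,7-dimethylnon-1-en-4-yl methanesulfonate
Conditions: H2O2 (anhydrous, ca. 2 M in Et2O, 10 equiv), H3PMo12O40 (2 mol%), Et2O, 0 °C → rt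
Reagents that add atoms: hydrogen peroxide, OO
Why: Acid-catalysed perhydrolysis of the epoxide: hydrogen peroxide attacks the tertiary oxirane carbon (best able to carry positive charge, not deactivated by the hydroxymethyl group) from the back in a borderline SN2 opening, so C7 is set as R by inversion while carbinol C8 keeps its S configuration.

Step 14
Reactants: 17 (3R,4S,7R,8S)-7-hydroperoxy-8,9-dihydroxy-3,7-dimethylnon-1-en-4-yl methanesulfonate
Product: 18 (1S)-1-[(3R,6R)-6-[(2R)-but-3-en-2-yl]-3-methyl-1,2-dioxan-3-yl]ethane-1,2-diol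
Conditions: KOtBu (1.0 equiv), 18-crown-6 (1.0 equiv), THF, −20 → 0 °C
Reagents that add atoms: none
Why: Intramolecular Williamson-type alkylation of the hydroperoxide: one equivalent of base deprotonates only the far more acidic OOH, and the peroxide anion displaces the secondary mesylate in a 6-exo-tet SN2 reaction with inversion, which sets the ring CH as R and leaves the quaternary centre untouched.

Step 15
Reactants: 18 (1S)-1-[(3R,6R)-6-[(2R)-but-3-en-2-yl]-3-methyl-1,2-dioxan-3-yl]ethane-1,2-diol
Product: 20 (2S)-2-[(3R,6R)-6-[(1S)-1,2-dihydroxyethyl]-6-methyl-1,2-dioxan-3-yl]propanoic acid, via dioxanyl propanal 19 (not isolated)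
Conditions: O3, MeCN/H2O (9:1), 0 °C, N2 purge; then NaClO2, NaH2PO4, 2-methyl-2-butene, 0 °C → rt
Reagents that add atoms: ozone, [O-][O+]=O; water, O; sodium chlorite, [Na+].[O-]Cl=O
Why: Ozonolysis of the only alkene in wet acetonitrile gives the aldehyde directly, and buffered Pinnick oxidation in the same pot converts it to the acid without epimerising the α-centre; the dialkyl peroxide and the diol are inert to both oxidants.

Step 16
Reactants: 20 (2S)-2-[(3R,6R)-6-[(1S)-1,2-dihydroxyethyl]-6-methyl-1,2-dioxan-3-yl]propanoic acid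
Product: 21 (2S)-2-[(3R,6R)-6-formyl-6-methyl-1,2-dioxan-3-yl]propanoic acid
Conditions: NaIO4 (1.2 equiv), THF/pH 7 buffer, 0 °C → rt; used crude
Reagents that add atoms: none
Why: Malaprade glycol cleavage by periodate removes the terminal carbon and leaves a non-enolisable α-peroxy aldehyde; the carbinol centre destroyed here was only a relay.

Step 17
Reactants: 21 (2S)-2-[(3R,6R)-6-formyl-6-methyl-1,2-dioxan-3-yl]propanoic acid
Product: 22 (2S)-2-[(3R,6R)-6-ethenyl-6-methyl-1,2-dioxan-3-yl]propanoic acid
Conditions: Ph3PCH3Br (2.5 equiv), KHMDS (2.4 equiv), THF, 0 °C; then 21, −78 → 0 °C; aq. NaH2PO4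
Reagents that add atoms: methyltriphenylphosphonium bromide, C[P+](c1ccccc1)(c1ccccc1)c1ccccc1.[Br-]
Why: Wittig methylenation: the first equivalent of ylide turns the acid into its carboxylate, which makes the α-proton non-acidic and so blocks epimerisation and β-elimination of the peroxide, while the aldehyde is converted through the oxaphosphetane into the vinyl group.

Step 18
Reactants: 22 (2S)-2-[(3R,6R)-6-ethenyl-6-methyl-1,2-dioxan-3-yl]propanoic acid
Product: 23 methyl (2S)-2-[(3R,6R)-6-ethenyl-6-methyl-1,2-dioxan-3-yl]propanoate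
Conditions: Me3SiCHN2, toluene/MeOH (4:1), 0 °C
Reagents that add atoms: (trimethylsilyl)diazomethane, C[Si](C)(C)C=[N+]=[N-]
Why: Methyl ester formation with (trimethylsilyl)diazomethane is neutral and fast, so the β-peroxy acid is esterified without risk to its stereocentres.

Step 19
Reactants: 10 [2-(but-3-yn-1-yl)-3,3-dimethylcyclohex-1-en-1-yl]methyl acetate; 23 methyl (2S)-2-[(3R,6R)-6-ethenyl-6-methyl-1,2-dioxan-3-yl]propanoate
Product: 25 methyl (2S)-2-[(3R,6S)-6-[(3Z)-3-(5,5-dimethyl-3,4,5,6,7,8-hexahydronaphthalen-2(1H)-ylidene)propyl]-6-methyl-1,2-dioxan-3-yl]propanoate, via B-alkyl-9-BBN adduct 24 (not isolated)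
Conditions: 23 (1.3 equiv), 9-BBN-H dimer (0.95 B–H per alkene), THF, rt → 24; then 10 (1.0 equiv), Pd2(dba)3 (2.5 mol%), AsPh3 (20 mol%), K3PO4 (3 M aq., 3 equiv), THF/DMF, 50 °C; non-oxidative work-up
Reagents that add atoms: none
Why: Proposed new method: zerovalent palladium ionises the allylic acetate of 10 to a π-allyl complex, the primary terminus C1 and palladium then add syn across the tethered terminal alkyne (migratory insertion), and the alkenylpalladium so formed is intercepted by base-activated 24 through transmetalation and reductive elimination with retention. The closest known reactions are palladium-ene-type allyl–alkyne cyclisations that end with capture by an organometallic partner, and the B-alkyl Suzuki–Miyaura coupling of alkenyl halides; running both in one catalytic cycle is untested. Ring A closes in the 6-exo-dig mode through the C1–C2 bond, the C4a=C8a alkene staying where it is, because attack through the other, fully substituted allyl terminus could only give a cyclobutane. No stereocentre is created and those of 24 are remote from the reaction; the one stereogenic element formed, the C2=CH geometry, is fixed as Z (chain cis to C1) by the syn insertion and the retentive coupling. The step needs insertion to precede transmetalation: the intramolecular six-ring insertion, a weakly bound arsine ligand that leaves a coordination site for the alkyne, the acetate leaving group (no alkoxide is released that would activate the borane early) and the reluctance of allyl(alkyl)palladium to eliminate reductively should secure this, and a slight deficit of 9-BBN-H leaves no B–H to add to the alkyne. Survival of the peroxide bond is expected from the known inertness of dialkyl peroxides to boranes and to palladium cross-coupling at or below 50 °C.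

Step 20
Reactants: 25 methyl (2S)-2-[(3R,6S)-6-[(3Z)-3-(5,5-dimethyl-3,4,5,6,7,8-hexahydronaphthalen-2(1H)-ylidene)propyl]-6-methyl-1,2-dioxan-3-yl]propanoate
Product: 26 (2S)-2-[(3R,6S)-6-[(3Z)-3-(5,5-dimethyl-3,4,5,6,7,8-hexahydronaphthalen-2(1H)-ylidene)propyl]-6-methyl-1,2-dioxan-3-yl]propanoic acid
Conditions: LiOH·H2O (3 equiv), THF/MeOH/H2O, 0 °C → rt; then 0.5 M HCl to pH 4, 0 °C
Reagents that add atoms: lithium hydroxide, [Li+].[OH-]
Why: Saponification (BAc2): hydroxide adds to the ester carbonyl far faster than it can remove the hindered α-proton, so neither epimerisation nor retro-oxa-Michael opening of the dioxane is expected at 0 °C, and the alkenes and the peroxide are inert to aqueous LiOH.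

Compound list
1 | 2,2-dimethylcyclohexanone | CC1(C)CCCCC1=O | starting material
2 | methyl 3,3-dimethyl-2-oxocyclohexane-1-carboxylate (racemic, enolisable) | COC(=O)C1CCCC(C)(C)C1=O | intermediate
3 | methyl 3,3-dimethyl-2-{[(trifluoromethyl)sulfonyl]oxy}cyclohex-1-ene-1-carboxylate | COC(=O)C1=C(OS(=O)(=O)C(F)(F)F)C(C)(C)CCC1 | intermediate
4 | 4-(trimethylsilyl)but-3-yn-1-ol | C[Si](C)(C)C#CCCO | starting material
5 | (4-iodobut-1-yn-1-yl)trimethylsilane | C[Si](C)(C)C#CCCI | intermediate
6 | [4-(trimethylsilyl)but-3-yn-1-yl]zinc iodide | C[Si](C)(C)C#CCC[Zn]I | intermediate (not isolated)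
7 | methyl 3,3-dimethyl-2-[4-(trimethylsilyl)but-3-yn-1-yl]cyclohex-1-ene-1-carboxylate | COC(=O)C1=C(CCC#C[Si](C)(C)C)C(C)(C)CCC1 | intermediate
8 | {3,3-dimethyl-2-[4-(trimethylsilyl)but-3-yn-1-yl]cyclohex-1-en-1-yl}methanol | OCC1=C(CCC#C[Si](C)(C)C)C(C)(C)CCC1 | intermediate
9 | [2-(but-3-yn-1-yl)-3,3-dimethylcyclohex-1-en-1-yl]methanol | OCC1=C(CCC#C)C(C)(C)CCC1 | intermediate
10 | [2-(but-3-yn-1-yl)-3,3-dimethylcyclohex-1-en-1-yl]methyl acetate | CC(=O)OCC1=C(CCC#C)C(C)(C)CCC1 | intermediate
11 | geranyl acetate, (2E)-3,7-dimethylocta-2,6-dien-1-yl acetate | CC(C)=CCC/C(C)=C/COC(C)=O | starting material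
12 | (2E)-3-methyl-6-oxohex-2-en-1-yl acetate | O=CCC/C(C)=C/COC(C)=O | intermediate
13 | (2E,6S,7R)-6-hydroxy-3,7-dimethylnona-2,8-dien-1-yl acetate | C[C@H](C=C)[C@@H](O)CC/C(C)=C/COC(C)=O | intermediate
14 | (2E,6S,7R)-6-[(methanesulfonyl)oxy]-3,7-dimethylnona-2,8-dien-1-yl acetate | C[C@H](C=C)[C@@H](OS(C)(=O)=O)CC/C(C)=C/COC(C)=O | intermediate
15 | (3R,4S,7E)-9-hydroxy-3,7-dimethylnona-1,7-dien-4-yl methanesulfonate | C[C@H](C=C)[C@@H](OS(C)(=O)=O)CC/C(C)=C/CO | intermediate
16 | (3R,4S)-6-[(2S,3S)-3-(hydroxymethyl)-2-methyloxiran-2-yl]-3-methylhex-1-en-4-yl methanesulfonate | C[C@H](C=C)[C@@H](OS(C)(=O)=O)CC[C@]1(C)O[C@H]1CO | intermediate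
17 | (3R,4S,7R,8S)-7-hydroperoxy-8,9-dihydroxy-3,7-dimethylnon-1-en-4-yl methanesulfonate | C[C@H](C=C)[C@@H](OS(C)(=O)=O)CC[C@@](C)(OO)[C@@H](O)CO | intermediate
18 | (1S)-1-[(3R,6R)-6-[(2R)-but-3-en-2-yl]-3-methyl-1,2-dioxan-3-yl]ethane-1,2-diol | C[C@H](C=C)[C@H]1CC[C@](C)([C@@H](O)CO)OO1 | intermediate
19 | (2S)-2-[(3R,6R)-6-[(1S)-1,2-dihydroxyethyl]-6-methyl-1,2-dioxan-3-yl]propanal | C[C@H](C=O)[C@H]1CC[C@](C)([C@@H](O)CO)OO1 | intermediate (not isolated)
20 | (2S)-2-[(3R,6R)-6-[(1S)-1,2-dihydroxyethyl]-6-methyl-1,2-dioxan-3-yl]propanoic acid | C[C@H](C(=O)O)[C@H]1CC[C@](C)([C@@H](O)CO)OO1 | intermediate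
21 | (2S)-2-[(3R,6R)-6-formyl-6-methyl-1,2-dioxan-3-yl]propanoic acid | C[C@H](C(=O)O)[C@H]1CC[C@](C)(C=O)OO1 | intermediate
22 | (2S)-2-[(3R,6R)-6-ethenyl-6-methyl-1,2-dioxan-3-yl]propanoic acid | C[C@H](C(=O)O)[C@H]1CC[C@](C)(C=C)OO1 | intermediate
23 | methyl (2S)-2-[(3R,6R)-6-ethenyl-6-methyl-1,2-dioxan-3-yl]propanoate | C[C@H](C(=O)OC)[C@H]1CC[C@](C)(C=C)OO1 | intermediate
24 | methyl (2S)-2-[(3R,6S)-6-[2-(9-borabicyclo[3.3.1]nonan-9-yl)ethyl]-6-methyl-1,2-dioxan-3-yl]propanoate | C[C@H](C(=O)OC)[C@H]1CC[C@](C)(CCB2C3CCCC2CCC3)OO1 | intermediate (not isolated)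
25 | methyl (2S)-2-[(3R,6S)-6-[(3Z)-3-(5,5-dimethyl-3,4,5,6,7,8-hexahydronaphthalen-2(1H)-ylidene)propyl]-6-methyl-1,2-dioxan-3-yl]propanoate | C[C@H](C(=O)OC)[C@H]1CC[C@](C)(CC/C=C2/CCC3=C(CCCC3(C)C)C2)OO1 | intermediate
26 | (2S)-2-[(3R,6S)-6-[(3Z)-3-(5,5-dimethyl-3,4,5,6,7,8-hexahydronaphthalen-2(1H)-ylidene)propyl]-6-methyl-1,2-dioxan-3-yl]propanoic acid | C[C@H](C(=O)O)[C@H]1CC[C@](C)(CC/C=C2/CCC3=C(CCCC3(C)C)C2)OO1 | target

Total step count: 20. Longest linear sequence: 13 steps (steps 8–20, from geranyl acetate 11); the acetate branch takes 7 steps (1–7).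

Steps most likely to fail

1. Step 19 (palladium cascade). The borate may transmetalate to the π-allyl intermediate before the alkyne has inserted, which would lead to reduced or directly alkylated allyl products. The π-allyl may also lose a β-hydrogen to give a diene, or zerovalent palladium may cleave the peroxide bond. The fallback uses known reaction types only, sets out from alcohol 9 and returns at 25. Alcohol 9 is converted with diethyl chlorophosphate and pyridine into [2-(but-3-yn-1-yl)-3,3-dimethylcyclohex-1-en-1-yl]methyl diethyl phosphate F1. Copper-catalysed borylative cyclisation (CuCl, Xantphos, KOtBu, B2pin2, THF) adds boron and copper syn across the alkyne with boron on the terminal carbon. The alkenylcopper then displaces the allylic phosphate at its primary carbon, which should give 2-[(Z)-(5,5-dimethyl-3,4,5,6,7,8-hexahydronaphthalen-2(1H)-ylidene)methyl]-4,4,5,5-tetramethyl-1,3,2-dioxaborolane F2 with boron cis to C1. Iododeboronation with retention (I2, aq. NaOH, THF, 0 °C) gives (2Z)-2-(iodomethylidene)-5,5-dimethyl-1,2,3,4,5,6,7,8-octahydronaphthalene F3. A conventional B-alkyl Suzuki–Miyaura coupling of this iodide with borane 24 (PdCl2(dppf), AsPh3, K3PO4, DMF/THF/H2O, rt) then delivers 25 with the same alkene geometry.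

2. Step 14 (dioxane closure). The peroxide anion may fragment through the neighbouring hydroxyl group (base-induced C–C cleavage of a β-hydroxy hydroperoxide). Alternatively, E2 loss of the mesylate toward the adjacent allylic hydrogen may outrun the 6-exo-tet displacement. The fallback closes the ring by conjugate addition instead; it sets out from aldehyde 12 and returns at acid 20. Horner–Wadsworth–Emmons reaction of 12 with methyl 2-(dimethoxyphosphoryl)propanoate (LiCl, DBU, MeCN) gives methyl (2E,6E)-8-acetoxy-2,6-dimethylocta-2,6-dienoate F4. Methanolysis (K2CO3, MeOH) gives methyl (2E,6E)-8-hydroxy-2,6-dimethylocta-2,6-dienoate F5. Sharpless epoxidation as in step 12 gives methyl (2E)-5-[(2S,3S)-3-(hydroxymethyl)-2-methyloxiran-2-yl]-2-methylpent-2-enoate F6. Perhydrolysis as in step 13 gives methyl (2E,6R,7S)-6-hydroperoxy-7,8-dihydroxy-2,6-dimethyloct-2-enoate F7. Amine-mediated intramolecular oxa-Michael addition (Et2NH, CF3CH2OH, rt) closes the ring to methyl (2S)-2-[(3R,6R)-6-[(1S)-1,2-dihydroxyethyl]-6-methyl-1,2-dioxan-3-yl]propanoate F8. This would form together with its epimers at the two new centres and must be separated by chromatography. Saponification (LiOH, THF/H2O, 0 °C) then returns acid 20. The price of this fallback is the loss of independent control over the ring CH and the α-carbon.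

3. Step 17 (methylenation). The ylide may attack the peroxide bond, or the α-peroxy aldehyde may fragment under the basic conditions before olefination takes place. The fallback sets out from 21 and returns at 23. Esterification first (Me3SiCHN2, toluene/MeOH, 0 °C) gives methyl (2S)-2-[(3R,6R)-6-formyl-6-methyl-1,2-dioxan-3-yl]propanoate F9. This is methylenated with one equivalent of the non-basic Tebbe reagent Cp2Ti(μ-CH2)(μ-Cl)AlMe2 (THF/toluene, −40 → 0 °C), the aldehyde reacting faster than the ester, to give 23 directly.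

Further compounds
F1 | step 19 | [2-(but-3-yn-1-yl)-3,3-dimethylcyclohex-1-en-1-yl]methyl diethyl phosphate | CCOP(=O)(OCC)OCC1=C(CCC#C)C(C)(C)CCC1
F2 | step 19 | 2-[(Z)-(5,5-dimethyl-3,4,5,6,7,8-hexahydronaphthalen-2(1H)-ylidene)methyl]-4,4,5,5-tetramethyl-1,3,2-dioxaborolane | CC1(C)OB(/C=C2/CCC3=C(CCCC3(C)C)C2)OC1(C)C
F3 | step 19 | (2Z)-2-(iodomethylidene)-5,5-dimethyl-1,2,3,4,5,6,7,8-octahydronaphthalene | I/C=C1/CCC2=C(CCCC2(C)C)C1
F4 | step 14 | methyl (2E,6E)-8-acetoxy-2,6-dimethylocta-2,6-dienoate | COC(=O)/C(C)=C/CC/C(C)=C/COC(C)=O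
F5 | step 14 | methyl (2E,6E)-8-hydroxy-2,6-dimethylocta-2,6-dienoate | COC(=O)/C(C)=C/CC/C(C)=C/CO
F6 | step 14 | methyl (2E)-5-[(2S,3S)-3-(hydroxymethyl)-2-methyloxiran-2-yl]-2-methylpent-2-enoate | COC(=O)/C(C)=C/CC[C@]1(C)O[C@H]1CO
F7 | step 14 | methyl (2E,6R,7S)-6-hydroperoxy-7,8-dihydroxy-2,6-dimethyloct-2-enoate | COC(=O)/C(C)=C/CC[C@@](C)(OO)[C@@H](O)CO
F8 | step 14 | methyl (2S)-2-[(3R,6R)-6-[(1S)-1,2-dihydroxyethyl]-6-methyl-1,2-dioxan-3-yl]propanoate | C[C@H](C(=O)OC)[C@H]1CC[C@](C)([C@@H](O)CO)OO1
F9 | step 17 | methyl (2S)-2-[(3R,6R)-6-formyl-6-methyl-1,2-dioxan-3-yl]propanoate | C[C@H](C(=O)OC)[C@H]1CC[C@](C)(C=O)OO1
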